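**One-step world.** In a one-step world, starting material and activator give ring directly, one activator for each ring. Less activator than starting material is charged to red and teal, so activator is their limiting reagent. Its ledger has two entries: activator booked as ring and activator still free.

| flask | starting material | activator | temperature | remark | time |
|---|---|---|---|---|---|
| epsilon | 10 mM | 19 mM | −40 °C | run made earlier |  |
| alpha | 40 mM | 19 mM | −28 °C | run made earlier |  |
| red | 20 mM | 19.0 mM | −20 °C |  | 6.0 min |
| teal | 20 mM | 19.0 mM | −35 °C |  | 6.0 min |

| run | time / min | ring / % |
|---|---|---|
| epsilon | 1.00 | 1.4 |
| epsilon | 4.00 | 0.6 |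
| epsilon | 6.00 | 3.9 |
| epsilon | 10.0 | 5.4 |
| alpha | 0.417 | 0 |
| alpha | 1.33 | 1.3 |
| alpha | 2.50 | 7.4 |
| alpha | 4.00 | 10.0 |

(readings scatter by 1 percentage point)

* the flask that comes out highest in amount of ring, in percent of the starting material charged, or "all alike" when all lie within 1.5 percentage points (red / teal / all alike)
* ring at the end, in percent of the starting material charged, red
* ring at the end, in percent of the starting material charged, teal

- what was read earlier has a scatter of 1 percentage point, one standard deviation

**The ceiling.** Activator charged per starting material charged is 95.0%. This activator ceiling is the ring in percent that red or teal shows if each activator ends as ring.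

**Earlier entries.** The last alpha reading books 4.00 mM of activator as ring, out of 19 mM charged, after 4.00 min. The last epsilon reading books 0.540 mM after 10.0 min. Both readings carry the scatter.

**The forecast.** It names red, with 26% (12% to 38%) for red and 5.5% (3% to 9%) for teal, on this ground: “Ring closure should be intramolecular”. Its red figure is what the rule of thumb of rates doubling with temperature gives from the alpha run. The one-step ledger, a separate reckoning, books that figure as 5.20 mM of ring and closes with 13.8 mM of activator free. In the same ledger, the high end of the forecast for red closes with 60.0% of the activator free.

**The result.** Red gives 38.9% and teal 6.31%, so the highest flask is red.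

    starting material + activator → activated form (k = 0.513 M⁻¹ s⁻¹, Ea = 53.0 kJ mol⁻¹)
    activated form → ring (k = 0.00822 s⁻¹, Ea = 70.0 kJ mol⁻¹)
    starting material + activated form → open dimer (k = 0.172 M⁻¹ s⁻¹, Ea = 38.0 kJ mol⁻¹)
    activator + ring → over-reaction product (k = 0.314 M⁻¹ s⁻¹, Ea = 54.0 kJ mol⁻¹)
    (constants at −20 °C)

**Closed books.** At 6.00 min red holds 40.9% of the ceiling as ring, yet 13% of its activator is free. Booking one activator per ring and per activated form, one per two units of open dimer and two per over-reaction product gives 82.6% of the starting material charged, or 86.9% of the activator. The flask at −5 °C, with 0.031% of its activator free, books 95.0% against the ceiling of 95.0%. At 6.00 min red makes ring 2.16 times faster than it uses it up. At 60.0 min red holds 43.8% ring beside 20.5% over-reaction product, with 0% activator.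

The runs are simulated for substances that don't exist.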